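**Retrosynthetic overview**
1. The target is a trans-2-aryl-3-methyl-2,3-dihydrobenzofuran (ring A = benzo ring, ring C = dihydrofuran O1/C2/C3/C3a/C7a, ring B = pendant aryl) with an anti-1,2-diol on C5. The route rests on C2 of ring C being the benzylic carbon of ring B and para to the ring B C4 methoxy group, so O1–C2 can be formed by hydride loss from C2 and capture of the cation by the ring A phenol oxygen.
2. C5–C1' is cut last: C5 aryllithium plus O-silyl (S)-lactic Weinreb amide, with C1' set by chelation-controlled ketone reduction.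
3. O1–C2 is cut next (DDQ dehydrogenative etherification of an (R)-1,2-diarylpropane phenol). Ring C is the only ring built; rings A and B are bought.
4. The C3 centre comes from iridium-catalysed asymmetric hydrogenation of an (E)-α-methylstilbene. Its geometry is fixed by copper-catalysed borylation of a ring B aryl propyne and iodine-selective Suzuki coupling with a ring A bromo iodo arene.

Key step: step 10

Assumption: benzofuran numbering (O1, C2, C3, C3a, C4–C7, C7a; side chain C1', C2') is used, and 3-hydroxy-4,5-dimethoxybenzaldehyde, 4-bromo-2-methoxyphenol and ethyl (S)-lactate are taken as the commercial starting materials.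

**Route**

Step 1
Reactants: 1 3-hydroxy-4,5-dimethoxybenzaldehyde
Product: 2 3,4-dimethoxy-5-[tri(propan-2-yl)silyloxy]benzaldehyde
Conditions: TIPSCl, imidazole, DMF, rt
Reagents that add atoms: triisopropylsilyl chloride, CC(C)[Si](Cl)(C(C)C)C(C)C
Why: Silyl ether formation on the only acidic OH; the bulky aryl TIPS ether should survive organolithium, borylation, cross-coupling, dilute acid and DDQ until fluoride removes it in step 14.

Step 2
Reactants: 2 3,4-dimethoxy-5-[tri(propan-2-yl)silyloxy]benzaldehyde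
Product: 3 [5-(2,2-dibromoethenyl)-2,3-dimethoxyphenoxy]tri(propan-2-yl)silane
Conditions: CBr4, PPh3, Zn dust, CH2Cl2, 0 °C → rt
Reagents that add atoms: carbon tetrabromide, BrC(Br)(Br)Br
Why: Corey–Fuchs (Ramirez) dibromoolefination, a Wittig reaction of Ph3P=CBr2 with the aryl aldehyde; the zinc variant avoids Ph3PBr2 and HBr, which could attack the silyl ether.

Step 3
Reactants: 3 [5-(2,2-dibromoethenyl)-2,3-dimethoxyphenoxy]tri(propan-2-yl)silane
Product: 5 [2,3-dimethoxy-5-(prop-1-yn-1-yl)phenoxy]tri(propan-2-yl)silane, via lithium acetylide 4 (not isolated)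
Conditions: n-BuLi (2.2 equiv), THF, −78 °C; then MeI, −78 °C → rt
Reagents that add atoms: iodomethane, CI
Why: Second stage of the Corey–Fuchs sequence: bromine–lithium exchange and Fritsch–Buttenberg–Wiechell rearrangement give the alkyne, the second equivalent of n-BuLi forms acetylide 4, and SN2 methylation caps it as the aryl propyne.

Step 4
Reactants: 5 [2,3-dimethoxy-5-(prop-1-yn-1-yl)phenoxy]tri(propan-2-yl)silane
Product: 6 2-[(1Z)-1-{3,4-dimethoxy-5-[tri(propan-2-yl)silyloxy]phenyl}prop-1-en-2-yl]-4,4,5,5-tetramethyl-1,3,2-dioxaborolane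
Conditions: B2pin2, CuCl (5 mol%), P(p-Tol)3 (6 mol%), NaOt-Bu (10 mol%), MeOH (2 equiv), THF, rt
Reagents that add atoms: bis(pinacolato)diboron, CC1(C)OB(OC1(C)C)B1OC(C)(C)C(C)(C)O1
Why: Copper-catalysed formal hydroboration of an aryl alkyl alkyne: the Cu–Bpin species adds syn with copper at the aryl-bearing carbon and boron at the methyl-bearing carbon, and protonolysis by MeOH with retention leaves H and Bpin cis, which fixes the later alkene geometry.

Step 5
Reactants: 7 4-bromo-2-methoxyphenol
Product: 8 4-bromo-2-iodo-6-methoxyphenol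
Conditions: NIS, TsOH·H2O (10 mol%), MeCN, 0 °C → rt
Reagents that add atoms: N-iodosuccinimide, O=C1CCC(=O)N1I
Why: Electrophilic aromatic iodination; the hydroxyl group is the strongest director and its para position is blocked by bromine, so iodine should enter at the one free ortho position.

Step 6
Reactants: 8 4-bromo-2-iodo-6-methoxyphenol
Product: 9 5-bromo-1-iodo-3-methoxy-2-(methoxymethoxy)benzene
Conditions: MOMCl, i-Pr2NEt, CH2Cl2, 0 °C → rt
Reagents that add atoms: chloromethyl methyl ether, COCCl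
Why: Williamson-type O-alkylation to the MOM acetal; it masks the phenol, which could otherwise add to the stilbene under the acidic iridium hydride conditions of step 8, and it is later cleaved by acid without loss of the aryl TIPS ether.

Step 7
Reactants: 6 2-[(1Z)-1-{3,4-dimethoxy-5-[tri(propan-2-yl)silyloxy]phenyl}prop-1-en-2-yl]-4,4,5,5-tetramethyl-1,3,2-dioxaborolane; 9 5-bromo-1-iodo-3-methoxy-2-(methoxymethoxy)benzene
Product: 10 {5-[(1E)-2-[5-bromo-3-methoxy-2-(methoxymethoxy)phenyl]prop-1-en-1-yl]-2,3-dimethoxyphenoxy}tri(propan-2-yl)silane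
Conditions: PdCl2(dppf) (4 mol%), K3PO4, 1,4-dioxane/H2O, 60 °C
Reagents that add atoms: none
Why: Suzuki–Miyaura coupling: zerovalent palladium inserts into C–I much faster than into the C–Br bond para to the donor oxygen, and transmetalation and reductive elimination go with retention, so the Z boronate should give the E stilbene with rings A and B trans.

Step 8
Reactants: 10 {5-[(1E)-2-[5-bromo-3-methoxy-2-(methoxymethoxy)phenyl]prop-1-en-1-yl]-2,3-dimethoxyphenoxy}tri(propan-2-yl)silane
Product: 11 5-bromo-1-[(2R)-1-{3,4-dimethoxy-5-[tri(propan-2-yl)silyloxy]phenyl}propan-2-yl]-3-methoxy-2-(methoxymethoxy)benzene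
Conditions: H2 (50 bar), [Ir(cod)(L)][B(C6H3-3,5-(CF3)2)4] (2 mol%; L = (S)-4-tert-butyl-2-[2-(di-o-tolylphosphanyl)phenyl]-4,5-dihydro-1,3-oxazole), CH2Cl2, rt
Reagents that add atoms: none
Why: Iridium-catalysed asymmetric hydrogenation of an unfunctionalised trisubstituted alkene (Pfaltz type), for which (E)-1,2-diarylpropenes are the standard substrates: the chiral P,N ligand selects the alkene face and sets the future C3; the (S)-ligand is expected to give the (R)-alkane by analogy with the parent system (the (R)-ligand is used if the ortho substituent reverses the sense), and aryl bromide, acetal and silyl ether are inert to this catalyst.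

Step 9
Reactants: 11 5-bromo-1-[(2R)-1-{3,4-dimethoxy-5-[tri(propan-2-yl)silyloxy]phenyl}propan-2-yl]-3-methoxy-2-(methoxymethoxy)benzene
Product: 12 4-bromo-2-methoxy-6-[(2R)-1-{3,4-dimethoxy-5-[tri(propan-2-yl)silyloxy]phenyl}propan-2-yl]phenol
Conditions: conc. HCl (cat.), MeOH/THF, 45 °C
Reagents that add atoms: none
Why: Acid-catalysed acetal cleavage (MOM removal) through the oxocarbenium ion, which methanol traps; aryl TIPS ethers are stable to dilute methanolic HCl and the stereocentre has no pathway to epimerise.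

Step 10
Reactants: 12 4-bromo-2-methoxy-6-[(2R)-1-{3,4-dimethoxy-5-[tri(propan-2-yl)silyloxy]phenyl}propan-2-yl]phenol
Product: 13 {5-[(2S,3S)-5-bromo-7-methoxy-3-methyl-2,3-dihydro-1-benzofuran-2-yl]-2,3-dimethoxyphenoxy}tri(propan-2-yl)silane (C3 is untouched; its descriptor changes from R to S only because C2 gains oxygen)
Conditions: DDQ (1.05 equiv), 4 Å MS, CH2Cl2, −20 → 0 °C
Reagents that add atoms: none
Why: Electron-rich ring B and DDQ form a donor–acceptor complex, and net hydride loss from the ring B benzylic CH2 (electron transfer, then hydrogen-atom transfer) leaves a cation at C2 that is delocalised onto the para C4 methoxy oxygen; the ring A phenol oxygen adds to it and the proton passes to DDQH−, which leaves as DDQH2. The closest known reaction type is the DDQ dehydrogenative benzylic C–H/O–H cyclisation of 2-(3-arylpropyl)phenols to flavans and of 2-arylethyl alcohols to isochromans. Ring C closes by 5-exo-trig attack of O1 on the exocyclic cationic carbon C2. The new C2 stereocentre is governed by the C3 stereocentre from step 8: ring B takes the face of the forming envelope opposite the C3 methyl group, and because trans is also the more stable isomer and the benzylic ether can re-ionise, 3S should translate into 2S. The step needs hydride abstraction at C2 and not at the tertiary C3–H or at the phenol, which is secured by the para-methoxy stabilisation available only to the C2 cation and by the C5 bromine, which makes ring A the poorer donor. It must also stop before a second dehydrogenation to the benzofuran, which the weakly donating aryloxy oxygen at C2, one equivalent of DDQ and low temperature are meant to ensure.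

Step 11
Reactants: 14 ethyl (2S)-2-hydroxypropanoate (ethyl (S)-lactate)
Product: 15 ethyl (2S)-2-[(tert-butyldimethylsilyl)oxy]propanoate
Conditions: TBSCl, imidazole, DMF, rt
Reagents that add atoms: tert-butyldimethylsilyl chloride, CC(C)(C)[Si](C)(C)Cl
Why: Silyl ether formation on the secondary alcohol; no base strong enough to enolise the ester is present, so the (S) centre is untouched.

Step 12
Reactants: 15 ethyl (2S)-2-[(tert-butyldimethylsilyl)oxy]propanoate
Product: 16 (2S)-2-[(tert-butyldimethylsilyl)oxy]-N-methoxy-N-methylpropanamide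
Conditions: MeNH(OMe)·HCl, i-PrMgCl, THF, −20 → 0 °C
Reagents that add atoms: N,O-dimethylhydroxylamine hydrochloride, CNOC.Cl
Why: Weinreb amide synthesis by aminolysis of the ester with the chloromagnesium amide made in the flask; at or below 0 °C the α-silyloxy centre should not epimerise.

Step 13
Reactants: 13 {5-[(2S,3S)-5-bromo-7-methoxy-3-methyl-2,3-dihydro-1-benzofuran-2-yl]-2,3-dimethoxyphenoxy}tri(propan-2-yl)silane; 16 (2S)-2-[(tert-butyldimethylsilyl)oxy]-N-methoxy-N-methylpropanamide
Product: 19 (2S)-2-[(tert-butyldimethylsilyl)oxy]-1-[(2S,3S)-2-{3,4-dimethoxy-5-[tri(propan-2-yl)silyloxy]phenyl}-7-methoxy-3-methyl-2,3-dihydro-1-benzofuran-5-yl]propan-1-one, via C5 aryllithium 17 (not isolated), via lithium hemiaminal adduct 18 (not isolated)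
Conditions: n-BuLi (1.05 equiv), THF, −78 °C; then 16, −78 → −20 °C; aq. NH4Cl
Reagents that add atoms: none
Why: Bromine–lithium exchange at C5 (faster at −78 °C than any deprotonation) gives aryllithium 17, which adds to the Weinreb amide to give the chelated tetrahedral adduct 18 that holds until the quench (Weinreb ketone synthesis), so over-addition is avoided and the α-silyloxy centre stays (S).

Step 14
Reactants: 19 (2S)-2-[(tert-butyldimethylsilyl)oxy]-1-[(2S,3S)-2-{3,4-dimethoxy-5-[tri(propan-2-yl)silyloxy]phenyl}-7-methoxy-3-methyl-2,3-dihydro-1-benzofuran-5-yl]propan-1-one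
Product: 20 (2S)-2-hydroxy-1-[(2S,3S)-2-(3-hydroxy-4,5-dimethoxyphenyl)-7-methoxy-3-methyl-2,3-dihydro-1-benzofuran-5-yl]propan-1-one
Conditions: Bu4NF (2.5 equiv), AcOH (2.5 equiv), THF, 0 °C → rt
Reagents that add atoms: none
Why: Fluoride-mediated desilylation cleaves both the aryl TIPS and the α-keto TBS ether, and buffering Bu4NF with AcOH should keep the medium from enolising the α-hydroxy ketone, so C2' remains (S).

Step 15
Reactants: 20 (2S)-2-hydroxy-1-[(2S,3S)-2-(3-hydroxy-4,5-dimethoxyphenyl)-7-methoxy-3-methyl-2,3-dihydro-1-benzofuran-5-yl]propan-1-one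
Product: 21 (1R,2S)-1-[(2S,3S)-2-(3-hydroxy-4,5-dimethoxyphenyl)-7-methoxy-3-methyl-2,3-dihydro-1-benzofuran-5-yl]propane-1,2-diol (CNP0229216.1)
Conditions: Zn(BH4)2 (Et2O solution), THF, −30 → 0 °C; aq. NH4Cl
Reagents that add atoms: none
Why: Chelation-controlled (Cram chelate) reduction: zinc bridges the ketone and α-hydroxyl oxygens and hydride arrives on the carbonyl face next to the small C2' hydrogen, which should give the anti diol, that is 1'R beside 2'S.

**Compound list**
1 | 3-hydroxy-4,5-dimethoxybenzaldehyde | COc1cc(C=O)cc(O)c1OC | starting material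
2 | 3,4-dimethoxy-5-[tri(propan-2-yl)silyloxy]benzaldehyde | COc1cc(C=O)cc(O[Si](C(C)C)(C(C)C)C(C)C)c1OC | intermediate
3 | [5-(2,2-dibromoethenyl)-2,3-dimethoxyphenoxy]tri(propan-2-yl)silane | COc1cc(C=C(Br)Br)cc(O[Si](C(C)C)(C(C)C)C(C)C)c1OC | intermediate
4 | lithium acetylide ({3,4-dimethoxy-5-[tri(propan-2-yl)silyloxy]phenyl}ethynyllithium) | COc1cc(C#C[Li])cc(O[Si](C(C)C)(C(C)C)C(C)C)c1OC | intermediate
5 | [2,3-dimethoxy-5-(prop-1-yn-1-yl)phenoxy]tri(propan-2-yl)silane | CC#Cc1cc(OC)c(OC)c(O[Si](C(C)C)(C(C)C)C(C)C)c1 | intermediate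
6 | 2-[(1Z)-1-{3,4-dimethoxy-5-[tri(propan-2-yl)silyloxy]phenyl}prop-1-en-2-yl]-4,4,5,5-tetramethyl-1,3,2-dioxaborolane | C/C(B1OC(C)(C)C(C)(C)O1)=C\c1cc(OC)c(OC)c(O[Si](C(C)C)(C(C)C)C(C)C)c1 | intermediate
7 | 4-bromo-2-methoxyphenol | COc1cc(Br)ccc1O | starting material
8 | 4-bromo-2-iodo-6-methoxyphenol | COc1cc(Br)cc(I)c1O | intermediate
9 | 5-bromo-1-iodo-3-methoxy-2-(methoxymethoxy)benzene | COCOc1c(I)cc(Br)cc1OC | intermediate
10 | {5-[(1E)-2-[5-bromo-3-methoxy-2-(methoxymethoxy)phenyl]prop-1-en-1-yl]-2,3-dimethoxyphenoxy}tri(propan-2-yl)silane | C/C(c1cc(Br)cc(OC)c1OCOC)=C\c1cc(OC)c(OC)c(O[Si](C(C)C)(C(C)C)C(C)C)c1 | intermediate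
11 | 5-bromo-1-[(2R)-1-{3,4-dimethoxy-5-[tri(propan-2-yl)silyloxy]phenyl}propan-2-yl]-3-methoxy-2-(methoxymethoxy)benzene | COCOc1c(OC)cc(Br)cc1[C@H](C)Cc1cc(OC)c(OC)c(O[Si](C(C)C)(C(C)C)C(C)C)c1 | intermediate
12 | 4-bromo-2-methoxy-6-[(2R)-1-{3,4-dimethoxy-5-[tri(propan-2-yl)silyloxy]phenyl}propan-2-yl]phenol | COc1cc(Br)cc([C@H](C)Cc2cc(OC)c(OC)c(O[Si](C(C)C)(C(C)C)C(C)C)c2)c1O | intermediate
13 | {5-[(2S,3S)-5-bromo-7-methoxy-3-methyl-2,3-dihydro-1-benzofuran-2-yl]-2,3-dimethoxyphenoxy}tri(propan-2-yl)silane | COc1cc([C@H]2Oc3c(OC)cc(Br)cc3[C@@H]2C)cc(O[Si](C(C)C)(C(C)C)C(C)C)c1OC | intermediate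
14 | ethyl (2S)-2-hydroxypropanoate | CCOC(=O)[C@H](C)O | starting material
15 | ethyl (2S)-2-[(tert-butyldimethylsilyl)oxy]propanoate | CCOC(=O)[C@H](C)O[Si](C)(C)C(C)(C)C | intermediate
16 | (2S)-2-[(tert-butyldimethylsilyl)oxy]-N-methoxy-N-methylpropanamide | CON(C)C(=O)[C@H](C)O[Si](C)(C)C(C)(C)C | intermediate
17 | C5 aryllithium from 13 | COc1cc([C@H]2Oc3c(OC)cc([Li])cc3[C@@H]2C)cc(O[Si](C(C)C)(C(C)C)C(C)C)c1OC | intermediate
18 | lithium hemiaminal (tetrahedral) adduct of 17 and 16 | COc1cc([C@H]2Oc3c(OC)cc(C(O[Li])(N(C)OC)[C@H](C)O[Si](C)(C)C(C)(C)C)cc3[C@@H]2C)cc(O[Si](C(C)C)(C(C)C)C(C)C)c1OC | intermediate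
19 | (2S)-2-[(tert-butyldimethylsilyl)oxy]-1-[(2S,3S)-2-{3,4-dimethoxy-5-[tri(propan-2-yl)silyloxy]phenyl}-7-methoxy-3-methyl-2,3-dihydro-1-benzofuran-5-yl]propan-1-one | COc1cc([C@H]2Oc3c(OC)cc(C(=O)[C@H](C)O[Si](C)(C)C(C)(C)C)cc3[C@@H]2C)cc(O[Si](C(C)C)(C(C)C)C(C)C)c1OC | intermediate
20 | (2S)-2-hydroxy-1-[(2S,3S)-2-(3-hydroxy-4,5-dimethoxyphenyl)-7-methoxy-3-methyl-2,3-dihydro-1-benzofuran-5-yl]propan-1-one | COc1cc([C@H]2Oc3c(OC)cc(C(=O)[C@H](C)O)cc3[C@@H]2C)cc(O)c1OC | intermediate
21 | (1R,2S)-1-[(2S,3S)-2-(3-hydroxy-4,5-dimethoxyphenyl)-7-methoxy-3-methyl-2,3-dihydro-1-benzofuran-5-yl]propane-1,2-diol | COc1cc([C@H]2Oc3c(OC)cc([C@@H](O)[C@H](C)O)cc3[C@@H]2C)cc(O)c1OC | target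

**Step count**
Total: 15 steps. Longest linear sequence: 11 steps (steps 1–4, 7–10, 13–15).

**Steps most likely to fail**

Step 10. The oxidant may attack the free phenol or the ring A benzylic C3–H, which would erode the C3 configuration through an ortho-quinone methide, or it may dehydrogenate the product further to the benzofuran. The fallback separates oxidation from ring closure and sets out from 11, where the phenol is still a MOM ether. DDQ in CH2Cl2/AcOH should acetoxylate the ring B benzylic CH2 to give (1RS,2S)-2-[5-bromo-3-methoxy-2-(methoxymethoxy)phenyl]-1-{3,4-dimethoxy-5-[tri(propan-2-yl)silyloxy]phenyl}propyl acetate F1 as a mixture of C1 epimers. HCl in MeOH/THF then removes the MOM group and ionises the acetate with no oxidant present, and the phenol closes ring C by SN1 etherification under thermodynamic (trans) control. The fallback comes back to the route at 13.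

Step 8. The ring A aryl group carries an ortho substituent next to the alkene, so slow turnover or poor facial selectivity is possible. The fallback gives up asymmetric catalysis for resolution and sets out from 10. Hydrogenation with achiral [Ir(cod)(PCy3)(py)]PF6 in CH2Cl2 (which spares the aryl bromide) should give racemic 5-bromo-1-(1-{3,4-dimethoxy-5-[tri(propan-2-yl)silyloxy]phenyl}propan-2-yl)-3-methoxy-2-(methoxymethoxy)benzene F2. Methanolic HCl then gives racemic 4-bromo-2-methoxy-6-(1-{3,4-dimethoxy-5-[tri(propan-2-yl)silyloxy]phenyl}propan-2-yl)phenol F3. Preparative chromatography on a chiral stationary phase separates the enantiomers, and the (R)-enantiomer rejoins the route at 12.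

Step 14. The α-hydroxy ketone may lose configuration at C2', or undergo ketol transposition, once basic fluoride and phenoxide are present. The fallback stages the deprotection around the reduction so the ketol never meets fluoride base, and sets out from 19. HF·pyridine in THF/pyridine at 0 °C should remove only the alkyl TBS group to give (2S)-1-[(2S,3S)-2-{3,4-dimethoxy-5-[tri(propan-2-yl)silyloxy]phenyl}-7-methoxy-3-methyl-2,3-dihydro-1-benzofuran-5-yl]-2-hydroxypropan-1-one F4. Zn(BH4)2 reduction under chelation control should give (1R,2S)-1-[(2S,3S)-2-{3,4-dimethoxy-5-[tri(propan-2-yl)silyloxy]phenyl}-7-methoxy-3-methyl-2,3-dihydro-1-benzofuran-5-yl]propane-1,2-diol F5. Bu4NF in THF at 0 °C then frees the ring B phenol, and the fallback comes back to the route at 21.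

**Further compounds**
F1 | step 10 | (1RS,2S)-2-[5-bromo-3-methoxy-2-(methoxymethoxy)phenyl]-1-{3,4-dimethoxy-5-[tri(propan-2-yl)silyloxy]phenyl}propyl acetate | COCOc1c(OC)cc(Br)cc1[C@H](C)C(OC(C)=O)c1cc(OC)c(OC)c(O[Si](C(C)C)(C(C)C)C(C)C)c1
F2 | step 8 | racemic 5-bromo-1-(1-{3,4-dimethoxy-5-[tri(propan-2-yl)silyloxy]phenyl}propan-2-yl)-3-methoxy-2-(methoxymethoxy)benzene | COCOc1c(OC)cc(Br)cc1C(C)Cc1cc(OC)c(OC)c(O[Si](C(C)C)(C(C)C)C(C)C)c1
F3 | step 8 | racemic 4-bromo-2-methoxy-6-(1-{3,4-dimethoxy-5-[tri(propan-2-yl)silyloxy]phenyl}propan-2-yl)phenol | COc1cc(Br)cc(C(C)Cc2cc(OC)c(OC)c(O[Si](C(C)C)(C(C)C)C(C)C)c2)c1O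
F4 | step 14 | (2S)-1-[(2S,3S)-2-{3,4-dimethoxy-5-[tri(propan-2-yl)silyloxy]phenyl}-7-methoxy-3-methyl-2,3-dihydro-1-benzofuran-5-yl]-2-hydroxypropan-1-one | COc1cc([C@H]2Oc3c(OC)cc(C(=O)[C@H](C)O)cc3[C@@H]2C)cc(O[Si](C(C)C)(C(C)C)C(C)C)c1OC
F5 | step 14 | (1R,2S)-1-[(2S,3S)-2-{3,4-dimethoxy-5-[tri(propan-2-yl)silyloxy]phenyl}-7-methoxy-3-methyl-2,3-dihydro-1-benzofuran-5-yl]propane-1,2-diol | COc1cc([C@H]2Oc3c(OC)cc([C@@H](O)[C@H](C)O)cc3[C@@H]2C)cc(O[Si](C(C)C)(C(C)C)C(C)C)c1OC
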